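**Retrosynthetic overview**
- Ring B halogens: C3–Cl and C2–Br come from the two C–O bonds of a ring B oxirane (O→Br at C2 with inversion, O→Cl at C3 with retention through a bromonium ion).
- The oxirane comes from 10-bromo-α-chamigrene by site- and face-selective epoxidation; this C–O bond formation sets C2 and C3.
- Ring B and the spiro centre (C1–C6 bond) come from a bicyclic bromo ether by acid ionisation of its two tertiary C–O bonds.
- Ring A (C6–C11 bond) and a temporary pyran ring (C7–O bond) come from (E)-nerolidol in one enantioselective bromonium cascade.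
- Order of ring formation: ring A with the pyran, then ring B, then the oxirane relay.

Assumptions: positions carry farnesane/chamigrene numbers (C1–C5 ring B, C6 spiro, C7–C11 ring A); racemic (E)-nerolidol is used, its carbinol centre is erased in step 2, so 2, 3, F4 and F5 are epimer pairs and their SMILES leave that centre (and the new CHBr centre of F4/F5) open; the catalyst enantiomer that gives the 10R bromide is used, its sense to be confirmed in the first run.

**Step 1**
Reactants: 1 (E)-nerolidol
Product: 2 (4aR,6R,8aR)-6-bromo-2-ethenyl-2,5,5,8a-tetramethyloctahydro-2H-chromene (farnesane numbering 6R,7R,10R; both C3 epimers)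
Conditions: NBS (1.05 equiv), 3,3'-bis(2,4,6-triisopropylphenyl)-1,1'-binaphthalene-2,2'-diyl 2-{3-[3,5-bis(trifluoromethyl)phenyl]ureido}phenyl phosphite (10 mol%, the enantiomer that gives 10R), toluene/CH2Cl2 1:1, −78 → −40 °C
Reagents that add atoms: N-bromosuccinimide, O=C1CCC(=O)N1Br
Why: Proposed new method: the phosphite phosphorus takes Br+ from NBS and hands it to the terminal C10=C11 alkene while the urea hydrogen-bonds the hydroxyl and holds the chain folded chair–chair, so that anti addition across C10=C11 and C6=C7 and closure of the C7–O bond run as one cascade and the catalyst decides the face at C10 (10R, Br equatorial, trans-fused); the closest known reactions are the phosphite–urea-catalysed enantioselective bromocyclisation of 2-geranylphenols (phenol oxygen as terminator) and the racemic BDSB or TBCO bromocyclisation of polyene alcohols, and what is new is an aliphatic tertiary alcohol as the C–O terminator of a catalytic enantioselective bromonium polyene cyclisation.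

**Step 2**
Reactants: 2 (4aR,6R,8aR)-6-bromo-2-ethenyl-2,5,5,8a-tetramethyloctahydro-2H-chromene
Product: 4 (6R,10R)-10-bromo-3,7,11,11-tetramethylspiro[5.5]undeca-2,7-diene (10-bromo-α-chamigrene), via ring-opened dienol 3 (not isolated)
Conditions: TfOH (10 mol%), HFIP/CH2Cl2 1:4, −40 → −10 °C, then Et3N quench
Reagents that add atoms: none
Why: Biomimetic cation–olefin spirocyclisation (Prins type, as for monocyclonerolidols): acid opens the tertiary C7–O bond with reversible E1 proton loss to the tetrasubstituted C6=C7 alkene (3), allylic ionisation at C3 follows, C6 attacks C1 to close ring B on the face anti to the pseudoaxial C11 methyl (Br equatorial, so C1 ends trans to Br and the spiro centre is 6R), and the C7 cation loses H8 to the thermodynamic endocyclic alkene; both C3 epimers of 2 converge.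

**Step 3**
Reactants: 4 (6R,10R)-10-bromo-3,7,11,11-tetramethylspiro[5.5]undeca-2,7-diene
Product: 5 (2R,3S,6R,10R)-10-bromo-2,3-epoxy-3,7,11,11-tetramethylspiro[5.5]undec-7-ene
Conditions: D-fructose-derived Shi ketone (1,2:4,5-di-O-isopropylidene-β-D-erythro-2,3-hexodiulo-2,6-pyranose, 30 mol%), Oxone (2KHSO5·KHSO4·K2SO4), K2CO3, Bu4NHSO4, MeCN/DMM–aq. Na2B4O7 buffer (pH 10.5), 0 °C
Reagents that add atoms: potassium peroxymonosulfate (active part of Oxone), [K+].[O-]S(=O)(=O)OO
Why: Shi asymmetric epoxidation (dioxirane, spiro transition state): the ring B alkene reacts in preference to the ring A alkene, which is flanked by the spiro and gem-dimethyl carbons, and oxygen is delivered to the face anti to the axial C7 branch (cis to C11), the face the D-fructose ketone is also expected to prefer by the spiro model, so C2 (R) and C3 (S) are set together.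

**Step 4**
Reactants: 5 (2R,3S,6R,10R)-10-bromo-2,3-epoxy-3,7,11,11-tetramethylspiro[5.5]undec-7-ene
Product: 6 (2S,3S,6R,10R)-2,10-dibromo-3,7,11,11-tetramethylspiro[5.5]undec-7-en-3-ol
Conditions: Li2NiBr4 (divalent nickel, from LiBr and NiBr2), THF, 0 °C → rt; aqueous pH 7 work-up
Reagents that add atoms: dilithium tetrabromonickelate, [Li+].[Li+].[Ni+2].[Br-].[Br-].[Br-].[Br-]
Why: SN2 oxirane opening by bromide at the secondary C2 (Fürst–Plattner trans-diaxial opening in the chair that keeps C11 equatorial) inverts C2 to S and leaves the C3–O bond untouched, giving the trans-diaxial bromohydrin.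

**Step 5**
Reactants: 6 (2S,3S,6R,10R)-2,10-dibromo-3,7,11,11-tetramethylspiro[5.5]undec-7-en-3-ol
Product: 9 (2S,3S,6R,10R)-2,10-dibromo-3-chloro-3,7,11,11-tetramethylspiro[5.5]undec-7-ene (target), via chlorosulfite 7 (not isolated), via bromonium chloride 8 (not isolated)
Conditions: SOCl2 (1.3 equiv), CH2Cl2, −40 → 0 °C
Reagents that add atoms: thionyl chloride, ClS(Cl)=O
Why: Deoxychlorination with neighbouring-group participation (Winstein-type anchimeric assistance): the antiperiplanar C2 bromine expels the axial chlorosulfite of 7 to form bromonium ion 8, which chloride opens at the tertiary C3 on the face the oxygen had occupied (double inversion, so retention at C3; Markovnikov and trans-diaxial), giving the trans bromochloride with C3 S and C2 S.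

**Compound list**
1 | (E)-nerolidol, (6E)-3,7,11-trimethyldodeca-1,6,10-trien-3-ol, racemic | C=CC(C)(O)CC/C=C(\C)CCC=C(C)C | starting material
2 | (4aR,6R,8aR)-6-bromo-2-ethenyl-2,5,5,8a-tetramethyloctahydro-2H-chromene, both C2 (chromene) epimers | C=CC1(C)CC[C@@H]2C(C)(C)[C@H](Br)CC[C@@]2(C)O1 | intermediate
3 | 5-[(5R)-5-bromo-2,6,6-trimethylcyclohex-1-en-1-yl]-3-methylpent-1-en-3-ol, both C3 epimers (ring-opened dienol) | C=CC(C)(O)CCC1=C(C)CC[C@@H](Br)C1(C)C | intermediate (not isolated)
4 | (6R,10R)-10-bromo-3,7,11,11-tetramethylspiro[5.5]undeca-2,7-diene (10-bromo-α-chamigrene) | CC1=CC[C@@H](Br)C(C)(C)[C@@]12CCC(C)=CC2 | intermediate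
5 | (2R,3S,6R,10R)-10-bromo-2,3-epoxy-3,7,11,11-tetramethylspiro[5.5]undec-7-ene | CC1=CC[C@@H](Br)C(C)(C)[C@@]12CC[C@](C)(O3)[C@H]3C2 | intermediate
6 | (2S,3S,6R,10R)-2,10-dibromo-3,7,11,11-tetramethylspiro[5.5]undec-7-en-3-ol | CC1=CC[C@@H](Br)C(C)(C)[C@@]12CC[C@](C)(O)[C@@H](Br)C2 | intermediate
7 | chlorosulfite ester of 6 at the C3 oxygen | CC1=CC[C@@H](Br)C(C)(C)[C@@]12CC[C@](C)(OS(Cl)=O)[C@@H](Br)C2 | intermediate (not isolated)
8 | C2–C3 bromonium chloride, bromine bridging the face opposite the former C3–O bond | CC1=CC[C@@H](Br)C(C)(C)[C@@]12CC[C@@](C)([Br+]3)[C@@H]3C2.[Cl-] | intermediate (not isolated)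
9 | (2S,3S,6R,10R)-2,10-dibromo-3-chloro-3,7,11,11-tetramethylspiro[5.5]undec-7-ene | CC1=CC[C@@H](Br)C(C)(C)[C@@]12CC[C@](C)(Cl)[C@@H](Br)C2 | target

**Step count and risks**
Total step count: 5. Longest linear sequence: 5.

The three steps most likely to fail:

Step 1 (the proposed new step). The risks are low enantioselectivity with an aliphatic alcohol terminator and direct bromoetherification of the C6=C7 alkene by the hydroxyl. The fallback uses known chemistry and sets out from 1. Racemic bromocyclisation with BDSB (Et2SBr·SbCl5Br, MeNO2, −25 °C) gives racemic 2, that is 2 together with its mirror image ent-2 F1. Step 2 then gives racemic 4, that is 4 together with ent-4 F2. The Shi epoxidation of step 3 sorts the two: 4 is the matched enantiomer and gives 5, while F2 is mismatched and is left unreacted or ends as the diastereomeric oxirane F3. F2 and F3 are removed by chromatography, with preparative chiral HPLC of 5 if needed. The fallback comes back to the route at 5, at the cost of at most half of the material.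

Step 2. The allylic C3–O bond ionises before the C7–O bond, so the ring A alkene must form while the allyl unit is already active. Drimane-type closures and diene formation compete, and the facial selectivity at C6 may be modest. The fallback sets out from 2 and masks the vinyl group. Br2 (1 equiv, CH2Cl2, −78 °C) gives the vinyl dibromide F4, in which the C3–O bond is no longer allylic. TsOH (benzene, 60 °C) then opens only the C7–O bond and equilibrates the ring alkene to the tetrasubstituted position, giving the ring-opened dibromo alcohol F5. Zinc dust (AcOH/Et2O, 0 °C) releases the vinyl group. The fallback comes back to the route at 3, now an isolated compound, which is closed to 4 in a separate step with HCO2H at 0 °C.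

Step 5. The risks are E1 loss of a proton from the bromonium ion (allylic bromide by-products) and addition of HCl to the ring A alkene. The fallback abandons the oxygen relay and sets out from 4. Direct Markovnikov anti bromochlorination of the ring B alkene with NBS and ClTi(OiPr)3 (CH2Cl2/hexanes, −20 °C) is followed by HPLC separation of the diastereomers. It comes back to the route at 9 and makes no new compound (F0).

**Further compounds**
F1 | step 1 | ent-2, (4aS,6S,8aS)-6-bromo-2-ethenyl-2,5,5,8a-tetramethyloctahydro-2H-chromene | C=CC1(C)CC[C@H]2C(C)(C)[C@@H](Br)CC[C@]2(C)O1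
F2 | step 1 | ent-4, (6S,10S)-10-bromo-3,7,11,11-tetramethylspiro[5.5]undeca-2,7-diene | CC1=CC[C@H](Br)C(C)(C)[C@]12CCC(C)=CC2
F3 | step 1 | (2R,3S,6S,10S)-10-bromo-2,3-epoxy-3,7,11,11-tetramethylspiro[5.5]undec-7-ene | CC1=CC[C@H](Br)C(C)(C)[C@]12CC[C@](C)(O3)[C@H]3C2
F4 | step 2 | (4aR,6R,8aR)-6-bromo-2-(1,2-dibromoethyl)-2,5,5,8a-tetramethyloctahydro-2H-chromene | BrCC(Br)C1(C)CC[C@@H]2C(C)(C)[C@H](Br)CC[C@@]2(C)O1
F5 | step 2 | 1,2-dibromo-5-[(5R)-5-bromo-2,6,6-trimethylcyclohex-1-en-1-yl]-3-methylpentan-3-ol | BrCC(Br)C(C)(O)CCC1=C(C)CC[C@@H](Br)C1(C)C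
F0 | step 5 | none | none
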